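All runs were computed with made-up constants, and the scatter is random.

The beta run cannot be called used up. At 31 min it shows 59.8 mM of target, so the equation alone would leave 140 mM of starting material and 160 mM of partner. Yet its rate has dropped from 6.50 mM/min to 0.641 mM/min, far less than it began with. So try, as a working assumption, a partner's balance with a further exit, a loss on its own clock.

| flask | starting material | partner | time |
|---|---|---|---|
| beta | 200 mM | 220 mM |  |
| theta | 600 mM | 220 mM |  |
| delta | 800 mM | 880 mM | 31 min |

| run | time / min | [target] / mM |
|---|---|---|
| beta run | 1.2 | 7.8 |
| beta run | 2.8 | 17.0 |
| beta run | 6.2 | 32.3 |
| beta run | 14 | 48.9 |
| beta run | 31 | 59.8 |
| theta run | 1.2 | 16.8 |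
| theta run | 2.8 | 27.7 |
| theta run | 6.2 | 50.7 |
| theta run | 14 | 77.8 |
| theta run | 31 | 94.5 |

(readings scatter by 1 mM)

- Overall: starting material + partner -> target.
- Constant volume, constant temperature.
- Readings of a species count what is bound in complexes too.
- "The second partner" is partner.
- An order is taken over about fifteen percent of the charge, up and down.

* order of the initial rate in [starting material], near the charge of the beta run, the rate being that where two percent of its starting material are target (one fixed amount of target, the same in the runs compared)
* target in the delta run at 31 min, as a share of the starting material charged

Two times then matter. Divide the target at 31 min by the mean rate up to 2.8 min, 6.07 mM/min, and you get the stop time, 9.85 min in the beta run. The theta run, with 600 mM of starting material and the same partner, reads about the same, 9.55 min. Divide the beta run's starting material by its rate and you get the fill time, 32.9 min. Their ratio in the beta run is 29.9%.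

For the delta run, I reckon as follows. The first readings lie nearest the point where the order is asked. Taken at one time, not at one amount of target, they give a mean order of 0.698 between the charges of the beta and theta runs. The partner's order cannot be read, since both runs charge 220 mM, so I assume one. The delta fill time becomes 12.5 min. I keep the stop time, and one minus the exponential of minus their ratio gives my estimate, 54.5%.

The forecast says 0.6 and 17%, noting that “four times as much partner could raise yield considerably”.

The delta run gives 69.1%, above my figure, and the order asked near the beta charge is 0.76. At the fixed amount of target, the theta run's rate is 12 mM/min against 6.6 mM/min in the beta run, a ratio of 1.8.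

    2 partner ⇌ reagent dimer, settled at all times (4.100 /M)
    starting material + reagent dimer → target + partner (1.200 /M/min)
    starting material + partner ⇌ idle substrate-reagent adduct, settled at all times (3.090 /M)
    partner → lost reagent (0.09120 /min)

Now use the stop time on the beta run. An exponential rise to 59.8 mM with that time reaches a quarter of the starting material charged at 17.8 min, and the beta run reaches it at 15.0 min.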